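The trap in oak was to read it as Friday's run over again, since the two hold the same charges. They differ in how the substrate arrives.

| flask | substrate | reagent | initiator | remark | time |
|---|---|---|---|---|---|
| Friday's | 0.050 M | 0.050 M | 5 mM | run made earlier |  |
| Tuesday's | 0.050 M | 0.050 M | 3.4 mM | run made earlier |  |
| Thursday's | 0.050 M | 0.050 M | 7.5 mM | run made earlier |  |
| Sunday's | 0.050 M | 0.075 M | 5 mM | run made earlier |  |
| cedar | 0.050 M | 0.0500 M | 5.0 mM | a single well-mixed tank run continuously and read at steady state, 10 h in it on average |  |
| oak | 0.050 M (fed, over 10.0 h) | 0.0500 M | 5.0 mM | a stirred flask in which substrate is dosed at a steady rate over 10.0 h without added volume, worked up at 10 h | 10 h |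
| ash | 0.050 M | 0.0500 M | 5.0 mM | everything together in a closed stirred flask, run for 10 h | 10 h |
| larch | 0.050 M | 0.0500 M (fed, over 10.0 h) | 5.0 mM | all but reagent at the start; reagent goes in evenly over 10.0 h, the run ends at 10 h | 10 h |

| run | time / h | target / % |
|---|---|---|
| Friday's | 1.00 | 90.8 |
| Friday's | 2.00 | 89.9 |
| Friday's | 3.00 | 90.1 |
| Friday's | 4.00 | 90.7 |
| Friday's | 5.00 | 89.8 |
| Friday's | 6.00 | 90.6 |
| Tuesday's | 0.500 | 84.5 |
| Tuesday's | 1.50 | 90.4 |
| Tuesday's | 3.00 | 89.9 |
| Tuesday's | 4.00 | 90.1 |
| Tuesday's | 6.00 | 89.9 |
| Tuesday's | 8.00 | 89.8 |
| Thursday's | 0.667 | 89.9 |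
| Thursday's | 1.00 | 90.0 |
| Thursday's | 2.00 | 89.8 |
| Thursday's | 3.00 | 90.1 |
| Thursday's | 5.00 | 90.9 |
| Thursday's | 8.00 | 89.9 |
| Sunday's | 1.50 | 96.1 |
| Sunday's | 3.00 | 96.2 |
| Sunday's | 5.00 | 95.7 |
| Sunday's | 6.00 | 95.1 |
| Sunday's | 8.00 | 95.1 |

(readings scatter by 0.5 percentage points)

- the stated concentrations are those of everything mixed, before any reaction; amounts are the same in each set-up
- the analysis behind the earlier runs scatters by 0.5 percentage points, standard deviation
- the feed brings no volume worth counting
- the earlier runs were made in a closed, stirred flask

* order of the set-ups by the amount of target at the outlet or at the end, in percent of the substrate put in, highest first (cedar / oak / ash / larch)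
* amount of target at the outlet or at the end, in percent of the substrate put in, cedar
* amount of target at the outlet or at the end, in percent of the substrate put in, oak
* amount of target at the outlet or at the end, in percent of the substrate put in, ash
* amount of target at the outlet or at the end, in percent of the substrate put in, larch

I began with the balance of the reagent, taking one reagent per target. I call the reagent ceiling C the charge of reagent over the charge of substrate, the most target the reagent can pay for. 100% was C for oak and for Friday's run.

Friday's run averaged 90.3%, so it stopped 9.7 percentage points under C. Sunday's run, with C at 150%, averaged 95.6%. Sunday's run differed from Friday's in its reagent, and it read 5.3 points higher. Friday's readings stayed flat within their scatter from the first one on, so I took the shortfall to belong to the time when substrate stands beside reagent and target.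

Friday's readings were at their plateau by 1.00 h, and the feed of oak lasts ten times as long. So I expected each portion of substrate in oak to be used before much more arrived, and I put oak above Friday's reading, close under C. I put ash at Friday's reading. In larch the substrate stands from the start while the reagent comes over 10.0 h, so I put larch last. Cedar I could not place.

The forecast gave ash > oak > cedar > larch, with 80.5% for cedar, 89% for oak, 90% for ash and 6% for larch, holding that “the yield is set by reagent”, and I set oak higher.

The flasks gave oak > cedar > ash > larch: oak 98.2%, cedar 92.9%, ash 90.3%, larch 47.5%.

    substrate + second chain carrier → by-product + first chain carrier (k = 1.20 × 10⁷ M⁻¹ h⁻¹)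
    initiator → 2 initiating radical (k = 0.620 h⁻¹)
    substrate + target → side product (k = 6.60 M⁻¹ h⁻¹)
    substrate + initiating radical → capped initiator + first chain carrier (k = 1.10 × 10⁵ M⁻¹ s⁻¹)
    reagent + first chain carrier → target + second chain carrier (k = 46000 M⁻¹ s⁻¹)
    2 first chain carrier → ended chains (k = 7.90 × 10⁸ M⁻¹ s⁻¹)

Substrate also reacts with target, and at the charged concentrations of ash that step alone gives target a half-life of 2.1 h, shorter than the 10 h of the run. In oak substrate stood at 0% after 5.00 h, and side product ended at 0%, against 4.33% in ash. Oak ended 1.8 points under C. The neighbour of oak with 0.020 M of reagent had reagent as its limiting reagent, with C at 40.0%. It ended with 0% of its reagent, 31.9% target and 16.3% side product. That percentage counts each side product as two, of which one came as target, so target and the reagent's share of side product add up to 40.1%.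

The numbers in the tables are simulated for an exercise; scatter was added.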